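Start from a ratio: the last target reading of the dusk run over that of the dawn run is 1.02, yet dawn carried 2.14 times the substrate, at the same 58 °C. Read that as a pseudo-first-order coupling: percent of target follows c(second intermediate), and that concentration grows from partner, not from substrate. Note the lag too. Dusk shows 1.5% target at 1.00 min, with 29.6% of the substrate consumed, so let capture agent and protic impurity take their share of partner first.

| flask | substrate | partner | capture agent | protic impurity | temperature | remark | time |
|---|---|---|---|---|---|---|---|
| dusk | 0.22 M | 0.60 M | 0.24 M | 0.072 M | 58 °C | run made earlier |  |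
| summer | 0.31 M | 0.60 M | 0.24 M | 0.072 M | 74 °C | run made earlier |  |
| dawn | 0.47 M | 0.60 M | 0.24 M | 0.072 M | 58 °C | run made earlier |  |
| Wednesday's | 0.24 M | 0.600 M | 0.240 M | 0.0720 M |  | at 50 °C until 50 s, from then on at 80 °C | 2.5 min |
| Tuesday's | 0.40 M | 0.600 M | 0.240 M | 0.0720 M |  | at 80 °C throughout | 2.5 min |

dusk run (percent of the substrate charged)

| time / min | target / % | substrate / % |
|---|---|---|
| 0.500 | 1.0 | 83.7 |
| 1.00 | 1.5 | 70.4 |
| 1.50 | 6.7 | 60.6 |
| 2.00 | 11.1 | 49.3 |
| 2.50 | 18.1 | 40.1 |

summer run (percent of the substrate charged)

| time / s | target / % | substrate / % |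
|---|---|---|
| 10.0 | 0.3 | 79.6 |
| 12.0 | 0 | 74.8 |
| 25.0 | 7.7 | 53.8 |
| 50.0 | 29.9 | 29.6 |

dawn run (percent of the substrate charged)

| time / min | target / % | substrate / % |
|---|---|---|
| 0.200 | 1.7 | 93.7 |
| 0.417 | 0.6 | 86.7 |
| 0.667 | 0.8 | 78.8 |
| 1.33 | 4.5 | 64.0 |
| 2.50 | 17.7 | 42.1 |

(each reading ± 1 percentage point)

1. the winner by amount of target, in percent of the substrate charged; "neither" if no more than 2 percentage points parts them (Wednesday's / Tuesday's / neither)
2. how much target is there at the end, in percent of the substrate charged: Wednesday's
3. how much target is there at the end, in percent of the substrate charged: Tuesday's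

- steps that have been proposed: substrate -> open intermediate; partner + protic impurity -> quenched reagent; open intermediate + second intermediate -> target; partner -> second intermediate; second intermediate + capture agent -> trapped intermediate

So count partner against substrate, assuming each of the two takes its whole charge, one for one:

cover = [c(partner) − c(protic impurity) − c(capture agent)] / c(substrate)

Tuesday's: 0.720
Wednesday's: 1.20

This ratio of deliverable partner to substrate charged is the cover. Now turn the question round. For Tuesday's to win, Wednesday's must end below 72.0%, which means a mean pace over its 100 s at 80 °C below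

needed pace = 0.432 /min

Take the summer run, colder at 74 °C. Between 25.0 s and 50.0 s its target climbed at

read pace = 0.533 /min

That is faster than needed. Remove the lag, with summer target still at 0% at 12.0 s, and Wednesday's reaches

78.1%

Tuesday's, hot for 2.5 min, needs a slower pace than that reading: 0.288 /min. My reckoning: Tuesday's near its cover, Wednesday's ahead.

The forecast also names Wednesday's, with 84% against 68%, holding that “the 50 °C stage spends capture agent while conserving partner”. Its Wednesday's stands higher than mine. Its Tuesday's stands lower than my cover.

The flask gives 80.3% for Wednesday's and 74.6% for Tuesday's: Wednesday's wins.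

    substrate → open intermediate (k = 0.00270 /s, Ea = 85.0 kJ/mol)
    partner + protic impurity → quenched reagent (k = 0.0320 /M/s, Ea = 58.0 kJ/mol)
    open intermediate + second intermediate → target (k = 0.0200 /M/s, Ea = 62.0 kJ/mol)
    partner → second intermediate (k = 0.00290 /s, Ea = 97.0 kJ/mol)
    second intermediate + capture agent → trapped intermediate (k = 0.0400 /M/s, Ea = 47.0 kJ/mol)
    (constants at 50 °C)

Left for 25.0 min, Wednesday's at cover 1.20 reaches >99.9%, Tuesday's at cover 0.720 reaches 78.6%. The gap between the two flasks comes mainly from the difference in substrate charge: Tuesday's without that difference ends at 89.9%. Partner running short is a part of Tuesday's shortfall, with 0.0054% of it left at 2.50 min and 25.1% of the substrate still open intermediate; the trapping step is another part, for without it Tuesday's ends at 96.0%. Cut Tuesday's capture agent to 0.060 M and the cover climbs to 1.17; that flask ends at 93.1%.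

The numbers in the tables were computed for substances that don't exist, and the scatter is random.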